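**Plan**
- Retrosynthesis: the O7 aroyl group and both silyl groups come off last. The C5–O bond is traced back, through a six-membered carbonate on O7, to a C4=C5 ring alkene, which is cut by ring-closing metathesis. The open chain is then cut at C6–C7 and C9–C10 (two 2-substituted allyl additions) and at the C8–CH2O bond (auxiliary alkylation).
- Enabling feature: in the ten-membered carbocycle (C1 = methylidene carbon, counted round to C10), C5 is a methyl-bearing tertiary carbinol, 1,3-cis to the C7 oxygen and next to the C4 methylene. C4=C5 is therefore a latent ring alkene, and O7 is a built-in arm for delivering oxygen to C5.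
- Forward order: C8 is set first, then C9–C10 is joined (Sakurai addition), then C6–C7 (allylboration). The only ring closes at C4=C5 in step 12, followed by carbonate cyclisation, deiodination, methanolysis, C7 acylation and desilylation.
- Stereochemistry: C8 comes from the (S)-benzyloxazolidinone, C9 from Cram chelation (anti to isopropyl), C7 from the (−)-α-pinene-derived borane, and C5 from the O7 carbonate tether (cis to O7).

Key step: step 12

Remark: the ring alkene of 20 is written as the Z isomer expected for this ring size; the E isomer would be carried through the same steps, because C4 ends as a methylene group and C5 is fixed by the tether.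

**Route**

Step 1
Reactants: 1 (S)-4-benzyl-1,3-oxazolidin-2-one; 2 3-methylbutanoyl chloride
Product: 3 (S)-4-benzyl-3-(3-methylbutanoyl)-1,3-oxazolidin-2-one
Conditions: n-BuLi, THF, −78 °C; then 2, −78 to 0 °C
Reagents that add atoms: none
Why: N-acylation of the lithiated oxazolidinone by an acid chloride is the standard loading of an Evans auxiliary and creates no stereocentre.

Step 2
Reactants: 3; 4 benzyl chloromethyl ether
Product: 5 (4S)-4-benzyl-3-[(2R)-2-[(benzyloxy)methyl]-3-methylbutanoyl]-1,3-oxazolidin-2-one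
Conditions: TiCl4, i-Pr2NEt, CH2Cl2, 0 °C; then 4, 0 °C
Reagents that add atoms: none
Why: Evans alkylation of the chelated Z titanium enolate with the oxocarbenium-type electrophile takes place on the face away from the C4 benzyl group of the auxiliary, which sets the future C8 as the (2R) acyl carbon.

Step 3
Reactants: 5
Product: 6 (2S)-2-[(benzyloxy)methyl]-3-methylbutan-1-ol
Conditions: LiBH4, MeOH (1 equiv), Et2O, 0 °C
Reagents that add atoms: none
Why: Reductive cleavage of the imide by LiBH4 releases the primary alcohol and the recoverable auxiliary without touching the adjacent stereocentre.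

Step 4
Reactants: 6
Product: 7 (2R)-2-[(benzyloxy)methyl]-3-methylbutanal
Conditions: Dess–Martin periodinane, CH2Cl2, 0 °C to rt; used crude
Reagents that add atoms: none
Why: Dess–Martin oxidation works under near-neutral conditions, so the α-branched aldehyde should form without enolisation and is used at once.

Step 5
Reactants: 8 [2-(chloromethyl)prop-2-en-1-yl]trimethylsilane; 9 allylmagnesium bromide
Product: 10 trimethyl(2-methylidenehex-5-en-1-yl)silane
Conditions: CuI (5 mol%), THF, −20 °C to rt
Reagents that add atoms: none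
Why: Copper-catalysed allyl–allyl coupling of a Grignard reagent with an allylic chloride gives the same 2-substituted allylsilane by either the SN2 or the SN2′ path.

Step 6
Reactants: 7; 10
Product: 11 (2R,3S)-1-(benzyloxy)-5-methylidene-2-(propan-2-yl)non-8-en-3-ol
Conditions: TiCl4 (1.1 equiv), CH2Cl2, −78 °C; then 10, −78 °C
Reagents that add atoms: none
Why: In this chelation-controlled Hosomi–Sakurai addition, TiCl4 ties the aldehyde and benzyl ether oxygens into a six-membered chelate, and the allylsilane attacks the face away from the isopropyl group (Cram chelate model), which sets C9 anti to the isopropyl group.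

Step 7
Reactants: 11
Product: 12 tert-butyl{[(2R,3S)-1-(benzyloxy)-5-methylidene-2-(propan-2-yl)non-8-en-3-yl]oxy}dimethylsilane
Conditions: TBSOTf, 2,6-lutidine, CH2Cl2, −78 to 0 °C
Reagents that add atoms: tert-butyldimethylsilyl trifluoromethanesulfonate, CC(C)(C)[Si](C)(C)OS(=O)(=O)C(F)(F)F
Why: Silylation of a hindered secondary alcohol with the silyl triflate and a hindered base is routine and leaves the stereocentres and alkenes untouched.

Step 8
Reactants: 12
Product: 13 (2R,3S)-3-[(tert-butyldimethylsilyl)oxy]-5-methylidene-2-(propan-2-yl)non-8-en-1-ol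
Conditions: lithium 4,4′-di-tert-butylbiphenylide (LiDBB), THF, −78 °C; NH4Cl
Reagents that add atoms: none
Why: Reductive debenzylation by an arene radical anion cleaves the benzyl ether while isolated alkenes and the silyl ether are inert at −78 °C.

Step 9
Reactants: 13
Product: 14 (2S,3S)-3-[(tert-butyldimethylsilyl)oxy]-5-methylidene-2-(propan-2-yl)non-8-enal
Conditions: Dess–Martin periodinane, pyridine, CH2Cl2, 0 °C to rt; used crude
Reagents that add atoms: none
Why: Dess–Martin oxidation gives the α-branched β-silyloxy aldehyde under conditions that cause neither epimerisation nor β-elimination.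

Step 10
Reactants: 14; 15 (2-methylprop-2-en-1-yl)magnesium chloride
Product: 18 (4R,5R,6S)-6-[(tert-butyldimethylsilyl)oxy]-2-methyl-8-methylidene-5-(propan-2-yl)dodeca-1,11-dien-4-ol, via B-(2-methylallyl)diisopinocampheylborane 16 (not isolated), via C7 O-diisopinocampheylborinate 17 (not isolated)
Conditions: (+)-Ipc2BOMe [from (−)-α-pinene], 15, Et2O, −78 °C to rt; then 14, −78 °C; then NaOH, H2O2
Reagents that add atoms: (+)-B-methoxydiisopinocampheylborane, COB([C@H]1C[C@H]2C[C@@H]([C@@H]1C)C2(C)C)[C@H]1C[C@H]2C[C@@H]([C@@H]1C)C2(C)C (its atoms stay only in 16 and 17)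
Why: Brown allylboration runs through a closed six-membered chair transition state in which the isopinocampheyl groups of the (−)-α-pinene series send the methallyl group to the Re face of the aldehyde, so reagent control sets C7 as R (anti to isopropyl, 1,3-syn to the C9 oxygen) against the substrate bias.

Step 11
Reactants: 18
Product: 19 tert-butyl (4R,5R,6S)-6-[(tert-butyldimethylsilyl)oxy]-2-methyl-8-methylidene-5-(propan-2-yl)dodeca-1,11-dien-4-yl carbonate
Conditions: Boc2O, DMAP, MeCN, rt
Reagents that add atoms: di-tert-butyl dicarbonate, CC(C)(C)OC(=O)OC(=O)OC(C)(C)C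
Why: DMAP-catalysed acylation with Boc2O turns the secondary alcohol into the mixed tert-butyl carbonate needed later as the oxygen-delivering tether, with no change at any stereocentre.

Step 12
Reactants: 19
Product: 20 (4Z,7R,8R,9S)-7-[(tert-butoxycarbonyl)oxy]-9-[(tert-butyldimethylsilyl)oxy]-5-methyl-1-methylidene-8-(propan-2-yl)cyclodec-4-ene (ring numbered from the methylidene carbon)
Conditions: RuCl2(=CHPh)(H2IMes)(PCy3) (second-generation Grubbs catalyst, 15 mol% in portions), toluene (0.5 mM), 80 °C, argon sparge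
Reagents that add atoms: none
Why: By the Chauvin mechanism the ruthenium benzylidene exchanges with the monosubstituted C4 vinyl group, the resulting alkylidene adds [2+2] to the 1,1-disubstituted C5 alkene, and cycloreversion of the ruthenacyclobutane gives the C4=C5 bond and Ru=CH2, which leaves as ethylene on turnover. The closest known reaction type is ring-closing olefin metathesis to medium carbocycles that carry a trisubstituted ring alkene. The ten-membered carbocycle is closed end to end between C4 and C5, the two termini of the 1,11-diene, so the new double bond lies inside the ring. No stereocentre is formed, and the alkene geometry need not be controlled because C4 later becomes a methylene group and C5 is set by the carbonate tether. The step needs ring closure to win over dimerisation and the correct pairing among three alkenes; the pairing is secured because the C4 carbene with the C1 methylidene could only give a cyclobutene and the two 1,1-disubstituted alkenes only a tetrasubstituted cycloheptene. Ring closure is helped by the three contiguous substituted carbons C7 to C9, whose carbonate, isopropyl and silyloxy groups favour gauche turns of the chain, and by high dilution with slow catalyst addition.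

Step 13
Reactants: 20
Product: 21 cyclic carbonate of (4S,5S,7R,8R,9S)-9-[(tert-butyldimethylsilyl)oxy]-4-iodo-5-methyl-1-methylidene-8-(propan-2-yl)cyclodecane-5,7-diol
Conditions: IBr (1.2 equiv), toluene, −85 °C; Na2S2O3/NaHCO3 quench
Reagents that add atoms: iodine monobromide, BrI
Why: In this iodocarbonate cyclisation the iodonium ion on C4=C5 is opened at the more substituted C5 by the carbonate carbonyl oxygen in a 6-exo closure with loss of the tert-butyl group, and because the new six-membered carbonate must bridge C5 and C7 on one face of the ten-membered ring, the C5 oxygen is placed cis to the C7 oxygen while iodine adds anti at C4.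

Step 14
Reactants: 21
Product: 22 cyclic carbonate of (5R,7R,8R,9S)-9-[(tert-butyldimethylsilyl)oxy]-5-methyl-1-methylidene-8-(propan-2-yl)cyclodecane-5,7-diol
Conditions: Bu3SnH, AIBN (cat.), toluene, 80 °C
Reagents that add atoms: none
Why: Radical chain dehalogenation with tin hydride replaces the secondary iodide by hydrogen faster than the C4 radical can add across the ring, and it removes the only stereocentre (C4) that is not wanted.

Step 15
Reactants: 22
Product: 23 (5R,7R,8R,9S)-9-[(tert-butyldimethylsilyl)oxy]-5-methyl-1-methylidene-8-(propan-2-yl)cyclodecane-5,7-diol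
Conditions: K2CO3, MeOH, rt
Reagents that add atoms: none
Why: Base-catalysed transesterification of the cyclic carbonate with methanol frees the tertiary C5 and secondary C7 hydroxyl groups without touching the silyl ether or any stereocentre.

Step 16
Reactants: 24 4-hydroxybenzoic acid
Product: 25 tert-butyldimethylsilyl 4-[(tert-butyldimethylsilyl)oxy]benzoate
Conditions: TBSCl (2.3 equiv), imidazole, DMF, rt
Reagents that add atoms: tert-butyldimethylsilyl chloride, CC(C)(C)[Si](C)(C)Cl
Why: Imidazole-promoted silylation caps both the phenol and the carboxylic acid in one operation.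

Step 17
Reactants: 25
Product: 26 4-[(tert-butyldimethylsilyl)oxy]benzoyl chloride
Conditions: (COCl)2, DMF (cat.), CH2Cl2, 0 °C to rt
Reagents that add atoms: oxalyl chloride, O=C(Cl)C(Cl)=O
Why: The Vilsmeier-type chlorination converts a silyl ester directly into the acid chloride under neutral conditions, so the aryl silyl ether survives.

Step 18
Reactants: 23; 26
Product: 27 (5R,7R,8R,9S)-9-[(tert-butyldimethylsilyl)oxy]-5-hydroxy-5-methyl-1-methylidene-8-(propan-2-yl)cyclodecan-7-yl 4-[(tert-butyldimethylsilyl)oxy]benzoate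
Conditions: Et3N, DMAP, CH2Cl2, 0 °C to rt
Reagents that add atoms: none
Why: DMAP-catalysed acylation by an acid chloride should esterify the secondary C7 hydroxyl group selectively, because the tertiary C5 hydroxyl group reacts far more slowly.

Step 19
Reactants: 27
Product: 28 (5R,7R,8S,9S)-5,9-dihydroxy-5-methyl-1-methylidene-8-(propan-2-yl)cyclodecan-7-yl 4-hydroxybenzoate (CNP0293401.1)
Conditions: HF·pyridine, pyridine, THF, 0 °C to rt
Reagents that add atoms: none
Why: Buffered fluoride desilylation removes the aryl and the secondary silyl ether in one operation under conditions too mild for acyl migration or acid-induced transannular reactions.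

**Compound list**
1 | (S)-4-benzyl-1,3-oxazolidin-2-one | O=C1N[C@@H](Cc2ccccc2)CO1 | starting material
2 | 3-methylbutanoyl chloride | CC(C)CC(Cl)=O | starting material
3 | (S)-4-benzyl-3-(3-methylbutanoyl)-1,3-oxazolidin-2-one | CC(C)CC(=O)N1[C@@H](Cc2ccccc2)COC1=O | intermediate
4 | benzyl chloromethyl ether | ClCOCc1ccccc1 | starting material
5 | (4S)-4-benzyl-3-[(2R)-2-[(benzyloxy)methyl]-3-methylbutanoyl]-1,3-oxazolidin-2-one | c1ccccc1COC[C@@H](C(C)C)C(=O)N1[C@@H](Cc2ccccc2)COC1=O | intermediate
6 | (2S)-2-[(benzyloxy)methyl]-3-methylbutan-1-ol | c1ccccc1COC[C@@H](C(C)C)CO | intermediate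
7 | (2R)-2-[(benzyloxy)methyl]-3-methylbutanal | c1ccccc1COC[C@@H](C(C)C)C=O | intermediate
8 | [2-(chloromethyl)prop-2-en-1-yl]trimethylsilane | C=C(CCl)C[Si](C)(C)C | starting material
9 | allylmagnesium bromide | C=CC[Mg]Br | starting material
10 | trimethyl(2-methylidenehex-5-en-1-yl)silane | C=CCCC(=C)C[Si](C)(C)C | intermediate
11 | (2R,3S)-1-(benzyloxy)-5-methylidene-2-(propan-2-yl)non-8-en-3-ol | c1ccccc1COC[C@@H](C(C)C)[C@@H](O)CC(=C)CCC=C | intermediate
12 | tert-butyl{[(2R,3S)-1-(benzyloxy)-5-methylidene-2-(propan-2-yl)non-8-en-3-yl]oxy}dimethylsilane | c1ccccc1COC[C@@H](C(C)C)[C@@H](O[Si](C)(C)C(C)(C)C)CC(=C)CCC=C | intermediate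
13 | (2R,3S)-3-[(tert-butyldimethylsilyl)oxy]-5-methylidene-2-(propan-2-yl)non-8-en-1-ol | OC[C@@H](C(C)C)[C@@H](O[Si](C)(C)C(C)(C)C)CC(=C)CCC=C | intermediate
14 | (2S,3S)-3-[(tert-butyldimethylsilyl)oxy]-5-methylidene-2-(propan-2-yl)non-8-enal | O=C[C@@H](C(C)C)[C@@H](O[Si](C)(C)C(C)(C)C)CC(=C)CCC=C | intermediate
15 | (2-methylprop-2-en-1-yl)magnesium chloride | C=C(C)C[Mg]Cl | starting material
16 | B-(2-methylprop-2-en-1-yl)diisopinocampheylborane, (−)-α-pinene series (not isolated) | C=C(C)CB([C@H]1C[C@H]2C[C@@H]([C@@H]1C)C2(C)C)[C@H]1C[C@H]2C[C@@H]([C@@H]1C)C2(C)C | intermediate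
17 | O-diisopinocampheylboryl derivative of 18 at the C7 oxygen (not isolated) | C=C(C)C[C@@H](OB([C@H]1C[C@H]2C[C@@H]([C@@H]1C)C2(C)C)[C@H]1C[C@H]2C[C@@H]([C@@H]1C)C2(C)C)[C@@H](C(C)C)[C@@H](O[Si](C)(C)C(C)(C)C)CC(=C)CCC=C | intermediate
18 | (4R,5R,6S)-6-[(tert-butyldimethylsilyl)oxy]-2-methyl-8-methylidene-5-(propan-2-yl)dodeca-1,11-dien-4-ol | C=C(C)C[C@@H](O)[C@@H](C(C)C)[C@@H](O[Si](C)(C)C(C)(C)C)CC(=C)CCC=C | intermediate
19 | tert-butyl (4R,5R,6S)-6-[(tert-butyldimethylsilyl)oxy]-2-methyl-8-methylidene-5-(propan-2-yl)dodeca-1,11-dien-4-yl carbonate | C=C(C)C[C@@H](OC(=O)OC(C)(C)C)[C@@H](C(C)C)[C@@H](O[Si](C)(C)C(C)(C)C)CC(=C)CCC=C | intermediate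
20 | (4Z,7R,8R,9S)-7-[(tert-butoxycarbonyl)oxy]-9-[(tert-butyldimethylsilyl)oxy]-5-methyl-1-methylidene-8-(propan-2-yl)cyclodec-4-ene | C=C1CC/C=C(C)\C[C@@H](OC(=O)OC(C)(C)C)[C@@H](C(C)C)[C@@H](O[Si](C)(C)C(C)(C)C)C1 | intermediate
21 | cyclic carbonate of (4S,5S,7R,8R,9S)-9-[(tert-butyldimethylsilyl)oxy]-4-iodo-5-methyl-1-methylidene-8-(propan-2-yl)cyclodecane-5,7-diol | C=C1CC[C@H](I)[C@@](C)(OC(=O)O2)C[C@@H]2[C@@H](C(C)C)[C@@H](O[Si](C)(C)C(C)(C)C)C1 | intermediate
22 | cyclic carbonate of (5R,7R,8R,9S)-9-[(tert-butyldimethylsilyl)oxy]-5-methyl-1-methylidene-8-(propan-2-yl)cyclodecane-5,7-diol | C=C1CCC[C@@](C)(OC(=O)O2)C[C@@H]2[C@@H](C(C)C)[C@@H](O[Si](C)(C)C(C)(C)C)C1 | intermediate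
23 | (5R,7R,8R,9S)-9-[(tert-butyldimethylsilyl)oxy]-5-methyl-1-methylidene-8-(propan-2-yl)cyclodecane-5,7-diol | C=C1CCC[C@@](C)(O)C[C@@H](O)[C@@H](C(C)C)[C@@H](O[Si](C)(C)C(C)(C)C)C1 | intermediate
24 | 4-hydroxybenzoic acid | OC(=O)c1ccc(O)cc1 | starting material
25 | tert-butyldimethylsilyl 4-[(tert-butyldimethylsilyl)oxy]benzoate | CC(C)(C)[Si](C)(C)OC(=O)c1ccc(O[Si](C)(C)C(C)(C)C)cc1 | intermediate
26 | 4-[(tert-butyldimethylsilyl)oxy]benzoyl chloride | O=C(Cl)c1ccc(O[Si](C)(C)C(C)(C)C)cc1 | intermediate
27 | (5R,7R,8R,9S)-9-[(tert-butyldimethylsilyl)oxy]-5-hydroxy-5-methyl-1-methylidene-8-(propan-2-yl)cyclodecan-7-yl 4-[(tert-butyldimethylsilyl)oxy]benzoate | C=C1CCC[C@@](C)(O)C[C@@H](OC(=O)c2ccc(O[Si](C)(C)C(C)(C)C)cc2)[C@@H](C(C)C)[C@@H](O[Si](C)(C)C(C)(C)C)C1 | intermediate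
28 | (5R,7R,8S,9S)-5,9-dihydroxy-5-methyl-1-methylidene-8-(propan-2-yl)cyclodecan-7-yl 4-hydroxybenzoate | C=C1CCC[C@@](C)(O)C[C@@H](OC(=O)c2ccc(O)cc2)[C@@H](C(C)C)[C@@H](O)C1 | target

**Step count**
Total: 19 steps. Longest linear sequence: 16 steps (steps 1–4, 6–15, 18, 19). Step 5 and steps 16–17 are side branches.

**Steps most likely to fail**

1. Step 12 (ring closure). Intermolecular metathesis through the unhindered C4 vinyl group (dimers, oligomers) may outrun closure onto the 1,1-disubstituted alkene, or the carbene may not engage that alkene in a ten-membered transition state. No short detour keeps the same side chain, so the fallback forms the same C4–C5 bond by an intramolecular B-alkyl Suzuki–Miyaura coupling and brings in the C5 methyl group afterwards. It sets out from aldehyde 7 and silane precursor 8. Copper-catalysed coupling of 8 with vinylmagnesium bromide gives trimethyl(2-methylidenepent-4-en-1-yl)silane F1, one carbon shorter than 10. TiCl4-chelated addition of F1 to 7 gives the homoallylic alcohol F2, which is silylated to the silyl ether F3, debenzylated to the primary alcohol F4 and oxidised to the aldehyde F5 under the conditions of steps 7 to 9. (2-Bromoallyl)diisopinocampheylborane F6, made from Ipc2BBr of the (−)-α-pinene series and allene, adds to F5 through the borinate F7 and gives, after NaOH/H2O2, the 2-bromoallyl carbinol F8 with the C7 configuration of 18. Boc2O/DMAP gives the tert-butyl carbonate F9. Disiamylborane hydroborates only the monosubstituted alkene (alkylborane F10), and PdCl2(dppf), AsPh3 and Cs2CO3 in DMF/THF/H2O at high dilution close the ring to the 1,5-bis(methylidene)cyclodecane F11. IBr cyclises the C7 carbonate onto the C5 methylidene group to the iodomethyl cyclic carbonate F12, and Bu3SnH reduces CH2I to CH3. This gives compound 22, where the route is rejoined.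

2. Step 10 (methallylboration). Facial selectivity may be poor: the open-chain preference of aldehyde 14 (Felkin and 1,3-anti induction, which reinforce each other in this anti-configured β-silyloxy aldehyde) favours the C7 epimer and may erode reagent control. The fallback uses that bias and then inverts C7. It sets out from 14: methallyltrimethylsilane with BF3·OEt2 (Hosomi–Sakurai addition, CH2Cl2, −78 °C) should give the 7-epimeric alcohol (4S,5R,6S)-6-[(tert-butyldimethylsilyl)oxy]-2-methyl-8-methylidene-5-(propan-2-yl)dodeca-1,11-dien-4-ol F13 under substrate control. Mitsunobu reaction with 4-nitrobenzoic acid, PPh3 and DIAD (toluene, 0 °C to rt) inverts C7 and gives the 4-nitrobenzoate F14. K2CO3 in MeOH then releases alcohol 18, where the route is rejoined.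

3. Step 13 (carbonate cyclisation). The halogen may add to the C1 methylidene group, the iodonium ion may be captured across the ring by that alkene, or the C–O bond may form on the wrong face in an unfavourable ring conformer. The fallback delivers the oxygen by hydroxyl-directed epoxidation and hydride opening. It sets out from alcohol 18: ring-closing metathesis under the conditions of step 12 gives (4Z,7R,8R,9S)-9-[(tert-butyldimethylsilyl)oxy]-5-methyl-1-methylidene-8-(propan-2-yl)cyclodec-4-en-7-ol F15. VO(acac)2 with t-BuOOH (CH2Cl2, 0 °C) epoxidises only the ring alkene within reach of the free C7 hydroxyl group, on the face syn to it, giving the epoxy alcohol F16 (this holds for the Z alkene). LiAlH4 (THF, 0 °C) opens the epoxide at the less substituted C4 and gives diol 23, where the route is rejoined.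

**Further compounds**
F1 | step 12 | trimethyl(2-methylidenepent-4-en-1-yl)silane | C=CCC(=C)C[Si](C)(C)C
F2 | step 12 | (2R,3S)-1-(benzyloxy)-5-methylidene-2-(propan-2-yl)oct-7-en-3-ol | c1ccccc1COC[C@@H](C(C)C)[C@@H](O)CC(=C)CC=C
F3 | step 12 | tert-butyldimethylsilyl ether of F2 | c1ccccc1COC[C@@H](C(C)C)[C@@H](O[Si](C)(C)C(C)(C)C)CC(=C)CC=C
F4 | step 12 | (2R,3S)-3-[(tert-butyldimethylsilyl)oxy]-5-methylidene-2-(propan-2-yl)oct-7-en-1-ol | OC[C@@H](C(C)C)[C@@H](O[Si](C)(C)C(C)(C)C)CC(=C)CC=C
F5 | step 12 | (2S,3S)-3-[(tert-butyldimethylsilyl)oxy]-5-methylidene-2-(propan-2-yl)oct-7-enal | O=C[C@@H](C(C)C)[C@@H](O[Si](C)(C)C(C)(C)C)CC(=C)CC=C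
F6 | step 12 | B-(2-bromoprop-2-en-1-yl)diisopinocampheylborane, (−)-α-pinene series | C=C(Br)CB([C@H]1C[C@H]2C[C@@H]([C@@H]1C)C2(C)C)[C@H]1C[C@H]2C[C@@H]([C@@H]1C)C2(C)C
F7 | step 12 | O-diisopinocampheylboryl derivative of F8 | C=C(Br)C[C@@H](OB([C@H]1C[C@H]2C[C@@H]([C@@H]1C)C2(C)C)[C@H]1C[C@H]2C[C@@H]([C@@H]1C)C2(C)C)[C@@H](C(C)C)[C@@H](O[Si](C)(C)C(C)(C)C)CC(=C)CC=C
F8 | step 12 | (4R,5R,6S)-2-bromo-6-[(tert-butyldimethylsilyl)oxy]-8-methylidene-5-(propan-2-yl)undeca-1,10-dien-4-ol | C=C(Br)C[C@@H](O)[C@@H](C(C)C)[C@@H](O[Si](C)(C)C(C)(C)C)CC(=C)CC=C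
F9 | step 12 | tert-butyl carbonate of F8 | C=C(Br)C[C@@H](OC(=O)OC(C)(C)C)[C@@H](C(C)C)[C@@H](O[Si](C)(C)C(C)(C)C)CC(=C)CC=C
F10 | step 12 | B-alkyl bis(3-methylbutan-2-yl)borane from hydroboration of the terminal alkene of F9 | C=C(Br)C[C@@H](OC(=O)OC(C)(C)C)[C@@H](C(C)C)[C@@H](O[Si](C)(C)C(C)(C)C)CC(=C)CCCB(C(C)C(C)C)C(C)C(C)C
F11 | step 12 | (7R,8R,9S)-7-[(tert-butoxycarbonyl)oxy]-9-[(tert-butyldimethylsilyl)oxy]-1,5-bis(methylidene)-8-(propan-2-yl)cyclodecane | C=C1CCCC(=C)C[C@@H](OC(=O)OC(C)(C)C)[C@@H](C(C)C)[C@@H](O[Si](C)(C)C(C)(C)C)C1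
F12 | step 12 | cyclic carbonate of (5R,7R,8R,9S)-9-[(tert-butyldimethylsilyl)oxy]-5-(iodomethyl)-1-methylidene-8-(propan-2-yl)cyclodecane-5,7-diol | C=C1CCC[C@@](CI)(OC(=O)O2)C[C@@H]2[C@@H](C(C)C)[C@@H](O[Si](C)(C)C(C)(C)C)C1
F13 | step 10 | (4S,5R,6S)-6-[(tert-butyldimethylsilyl)oxy]-2-methyl-8-methylidene-5-(propan-2-yl)dodeca-1,11-dien-4-ol | C=C(C)C[C@H](O)[C@@H](C(C)C)[C@@H](O[Si](C)(C)C(C)(C)C)CC(=C)CCC=C
F14 | step 10 | (4R,5R,6S)-6-[(tert-butyldimethylsilyl)oxy]-2-methyl-8-methylidene-5-(propan-2-yl)dodeca-1,11-dien-4-yl 4-nitrobenzoate | C=C(C)C[C@@H](OC(=O)c1ccc(cc1)[N+](=O)[O-])[C@@H](C(C)C)[C@@H](O[Si](C)(C)C(C)(C)C)CC(=C)CCC=C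
F15 | step 13 | (4Z,7R,8R,9S)-9-[(tert-butyldimethylsilyl)oxy]-5-methyl-1-methylidene-8-(propan-2-yl)cyclodec-4-en-7-ol | C=C1CC/C=C(C)\C[C@@H](O)[C@@H](C(C)C)[C@@H](O[Si](C)(C)C(C)(C)C)C1
F16 | step 13 | (4R,5S,7R,8R,9S)-9-[(tert-butyldimethylsilyl)oxy]-4,5-epoxy-5-methyl-1-methylidene-8-(propan-2-yl)cyclodecan-7-ol | C=C1CC[C@H]2O[C@@]2(C)C[C@@H](O)[C@@H](C(C)C)[C@@H](O[Si](C)(C)C(C)(C)C)C1
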